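**Retrosynthetic overview**

- The strategy rests on the α-ketol unit of the ten-membered carbocycle C1–C10: the tertiary carbinol carbon C10 (methyl C14, ring oxygen) sits next to the C1 ketone, and its oxygen closes the furanone ring (O, C3, C2, C1, C10). This unit is taken back to a 1-acetylcyclononenol (C9 bonded to C1) carrying a C3 dimethyl ketal.
- Key disconnections, made in one operation: C9–C10 (1,2-shift, nine- to ten-membered ring) and O–C3 (furanone). The C15 PMB ether is removed last.
- The nine-membered ring is closed at C3–C4 by NiCl2/CrCl2 coupling of a C4 vinyl iodide with a C3 aldehyde, on a tetrahydrofuran template (C8–O–C10 methyl ketal) that holds both arms cis.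
- The cis-lactone (C6, C7) is made before that, by Barbier coupling at C6–C7 of a (Z)-2-(bromomethyl)enoate with (Z)-3-iodo-4-(PMB-oxy)but-2-enal.
- C8 and C1 come from (R)-5-(hydroxymethyl)butyrolactone (enolate allylation, then hydroxylation); MeLi turns the lactone carbonyl into the acetyl group (C10, C14). Ring order: template tetrahydrofuran, lactone, nine-membered ring, then ten-membered ring and furanone together.

Key step: step 19

Remark on the chemistry: the target is made as drawn (4Z, 6S, 7R, 8R, 10R, cis-fused 6,12-lactone). Atom numbers follow the carbocycle numbering in all intermediates (C11–C13 lactone carbons, C14 methyl, C15 on C4). Temporary centres (ketal carbon C10 in 9–25, carbinol carbon in 13 and in 24) are carried as mixtures because they are destroyed later.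

**Route**

Step 1
Reactants: 1 (R)-5-(hydroxymethyl)dihydrofuran-2(3H)-one
Product: 2 (R)-5-[(tert-butyldiphenylsilyloxy)methyl]dihydrofuran-2(3H)-one
Conditions: t-BuPh2SiCl, imidazole, DMF, rt
Reagents that add atoms: tert-butyldiphenylsilyl chloride, CC(C)(C)[Si](Cl)(c1ccccc1)c1ccccc1
Why: Standard silylation of a primary alcohol, which installs the bulky group that later shields one face of the lactone enolate.

Step 2
Reactants: 2 (R)-5-[(tert-butyldiphenylsilyloxy)methyl]dihydrofuran-2(3H)-one; 3 allyl bromide
Product: 5 (3S,5R)-3-allyl-5-[(tert-butyldiphenylsilyloxy)methyl]dihydrofuran-2(3H)-one, via lithium enolate 4 (not isolated)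
Conditions: LiN(i-Pr)2, THF, −78 °C; then 3, −78 to −40 °C
Reagents that add atoms: allyl bromide (3), C=CCBr
Why: Lactone enolate alkylation, in which the allyl group (C2, C3) enters trans to the C5 substituent; the configuration made here is erased again in step 3.

Step 3
Reactants: 5 (3S,5R)-3-allyl-5-[(tert-butyldiphenylsilyloxy)methyl]dihydrofuran-2(3H)-one
Product: 7 (3S,5R)-3-allyl-3-hydroxy-5-[(tert-butyldiphenylsilyloxy)methyl]dihydrofuran-2(3H)-one, via potassium enolate 6 (not isolated)
Conditions: KN(SiMe3)2, THF, −78 °C; then 2-(phenylsulfonyl)-3-phenyloxaziridine; NH4Cl quench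
Reagents that add atoms: 2-(phenylsulfonyl)-3-phenyloxaziridine, O=S(=O)(c1ccccc1)N1OC1c1ccccc1
Why: Davis enolate hydroxylation, in which the oxidant should approach the tetrasubstituted enolate anti to the silyloxymethyl group, so that the hydroxyl ends trans and the allyl group cis to it, which sets the carbinol centre C1 (the 1R centre of 29) from C8.

Step 4
Reactants: 7 (3S,5R)-3-allyl-3-hydroxy-5-[(tert-butyldiphenylsilyloxy)methyl]dihydrofuran-2(3H)-one
Product: 9 (3S,5R)-3-allyl-2-methoxy-2-methyl-5-[(tert-butyldiphenylsilyloxy)methyl]tetrahydrofuran-3-ol, via hydroxy ketone 8 (not isolated)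
Conditions: MeLi (2.3 equiv), THF, −78 °C; AcOH quench; then MeOH, CSA (cat.), 4 Å MS, rt
Reagents that add atoms: methyllithium, [Li]C; methanol, CO
Why: Addition of MeLi to the lactone should stop after one methyl (C14) because the α-alkoxide chelates the tetrahedral adduct, and Fischer-type ketalisation of the resulting lactol gives the cyclic methyl ketal, which masks C8–O as an ether and C10 as a ketal and holds the C7 and C2 arms cis on a five-membered ring.

Step 5
Reactants: 9 (3S,5R)-3-allyl-2-methoxy-2-methyl-5-[(tert-butyldiphenylsilyloxy)methyl]tetrahydrofuran-3-ol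
Product: 10 (3S,5R)-3-allyl-5-(hydroxymethyl)-2-methoxy-2-methyltetrahydrofuran-3-ol
Conditions: Bu4NF, THF, 0 °C to rt
Reagents that add atoms: none
Why: Fluoride cleavage of the silyl ether, to which the ketal and the tertiary alcohol are inert.

Step 6
Reactants: 10 (3S,5R)-3-allyl-5-(hydroxymethyl)-2-methoxy-2-methyltetrahydrofuran-3-ol
Product: 11 (2R,4S)-4-allyl-4-hydroxy-5-methoxy-5-methyltetrahydrofuran-2-carbaldehyde
Conditions: Dess–Martin periodinane, NaHCO3, CH2Cl2, 0 °C to rt
Reagents that add atoms: none
Why: Dess–Martin oxidation of the primary alcohol (C7) under buffered conditions that should not epimerise C8; the tertiary alcohol cannot be oxidised.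

Step 7
Reactants: 11 (2R,4S)-4-allyl-4-hydroxy-5-methoxy-5-methyltetrahydrofuran-2-carbaldehyde; 12 methyl acrylate
Product: 13 methyl 2-{hydroxy[(2R,4S)-4-allyl-4-hydroxy-5-methoxy-5-methyltetrahydrofuran-2-yl]methyl}acrylate
Conditions: 12 (neat, excess), DABCO (0.5 equiv), rt
Reagents that add atoms: methyl acrylate (12), C=CC(=O)OC
Why: Morita–Baylis–Hillman reaction, which is comparatively fast for an α-alkoxy aldehyde and brings in C11–C13; the new carbinol centre is removed in step 8.

Step 8
Reactants: 13 methyl 2-{hydroxy[(2R,4S)-4-allyl-4-hydroxy-5-methoxy-5-methyltetrahydrofuran-2-yl]methyl}acrylate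
Product: 14 methyl (Z)-2-(bromomethyl)-3-[(2R,4S)-4-allyl-4-hydroxy-5-methoxy-5-methyltetrahydrofuran-2-yl]acrylate
Conditions: N-bromosuccinimide, Me2S, CH2Cl2, −20 °C to rt
Reagents that add atoms: N-bromosuccinimide, O=C1CCC(=O)N1Br
Why: Corey–Kim-type activation of the allylic alcohol followed by SN2′ attack of bromide should give the rearranged primary bromide as the (Z)-2-(bromomethyl)enoate, the isomer with the ester trans to the C8 substituent.

Step 9
Reactants: 15 but-2-yne-1,4-diol
Product: 16 4-[(4-methoxybenzyl)oxy]but-2-yn-1-ol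
Conditions: NaH (1 equiv), 4-MeOC6H4CH2Cl, Bu4NI (cat.), THF/DMF, 0 °C to rt, diol in threefold excess
Reagents that add atoms: 4-methoxybenzyl chloride, COc1ccc(CCl)cc1
Why: Williamson etherification, made mono-selective by the excess of the cheap diol.

Step 10
Reactants: 16 4-[(4-methoxybenzyl)oxy]but-2-yn-1-ol
Product: 18 (Z)-3-iodo-4-[(4-methoxybenzyl)oxy]but-2-en-1-ol, via cyclic vinylalanate 17 (not isolated)
Conditions: NaAlH2(OCH2CH2OMe)2, THF, 0 °C; then I2, −78 to 0 °C
Reagents that add atoms: iodine, II
Why: Hydroxyl-directed trans-hydroalumination of the propargylic alcohol places aluminium on the distal alkyne carbon (C4) cis to the carbinol carbon (C6), and iodinolysis with retention gives the Z vinyl iodide whose iodine marks the site and the side where C3 is attached later.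

Step 11
Reactants: 18 (Z)-3-iodo-4-[(4-methoxybenzyl)oxy]but-2-en-1-ol
Product: 19 (Z)-3-iodo-4-[(4-methoxybenzyl)oxy]but-2-enal
Conditions: MnO2, CH2Cl2, rt
Reagents that add atoms: none
Why: Allylic oxidation with MnO2 under neutral conditions, which should leave the alkene geometry untouched.

Step 12
Reactants: 14 methyl (Z)-2-(bromomethyl)-3-[(2R,4S)-4-allyl-4-hydroxy-5-methoxy-5-methyltetrahydrofuran-2-yl]acrylate; 19 (Z)-3-iodo-4-[(4-methoxybenzyl)oxy]but-2-enal
Product: 21 cis-α-methylene-γ-butyrolactone bearing the tetrahydrofuran ketal at C7 and the (Z)-2-iodo-3-(4-methoxybenzyloxy)prop-1-enyl group at C6, via hydroxy ester 20 (not isolated)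
Conditions: indium powder (In), THF/H2O (1:1), rt; then PPTS (cat.), CH2Cl2, rt
Reagents that add atoms: (Z)-3-iodo-4-[(4-methoxybenzyl)oxy]but-2-enal (19), O=C/C=C(\I)COCc1ccc(OC)cc1
Why: Barbier-type 2-(alkoxycarbonyl)allylation, in which the Z-configured allylindium reacts at its γ-carbon C7 through a six-membered chair so that C6 and C7 come out syn and lactonise to the cis-lactone, while allylic 1,3-strain keeps C8–H in the alkene plane and the aldehyde should approach C7 anti to the C8–C9 bond (6R and 7R from 8R); the ether oxygen at C8 is a poor leaving group, so reductive 1,4-elimination is not expected.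

Step 13
Reactants: 21 cis-α-methylene-γ-butyrolactone bearing the tetrahydrofuran ketal at C7 and the iodoalkenyl group at C6
Product: 23 aldehyde in which the allyl group of 21 is cut down to CH2CHO (C2–C3), via secondary ozonide 22 (not isolated)
Conditions: O3, CH2Cl2, −78 °C (Sudan Red 7B end point); then PPh3, −78 °C to rt
Reagents that add atoms: ozone, [O-][O+]=O
Why: Ozonolysis with reductive work-up, chemoselective because the monosubstituted allyl alkene is far more electron-rich than the α-methylene lactone and the iodoalkene.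

Step 14
Reactants: 23 aldehyde with C3 formyl group and C4 vinyl iodide
Product: 24 bridged nine-membered carbinol (C3–C4 bond formed, C3–OH, tetrahydrofuran ketal bridging C8 and C1, cis-lactone at C6/C7)
Conditions: CrCl2 (8 equiv), NiCl2 (2 mol%), DMSO, rt, high dilution (2 mM)
Reagents that add atoms: none
Why: Intramolecular Nozaki–Hiyama–Kishi coupling, in which the vinylchromium species formed by way of zerovalent nickel adds only to the aldehyde, and ring closure is helped by the cis arms on the tetrahydrofuran, the Z alkene and the cis-lactone; the new carbinol centre is oxidised away in step 15.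

Step 15
Reactants: 24 bridged nine-membered carbinol
Product: 25 bridged nine-membered enone (C3 ketone)
Conditions: Dess–Martin periodinane, NaHCO3, CH2Cl2, 0 °C to rt
Reagents that add atoms: none
Why: Dess–Martin oxidation of the secondary allylic alcohol under buffered conditions; the tertiary C1 hydroxyl is untouched and the ring holds the Z geometry.

Step 16
Reactants: 25 bridged nine-membered enone
Product: 26 (1R,6S,7R,8R)-1-acetyl-1,8-dihydroxy nine-membered enone lactone (C3 ketone, in equilibrium with its lactols)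
Conditions: HCl (0.5 M aq), THF, rt
Reagents that add atoms: water, O
Why: Acid hydrolysis of the cyclic methyl ketal, which sets free the C10 ketone and the C8 hydroxyl; the α-hydroxyl makes this ketal sluggish, so aqueous mineral acid is used, which the PMB ether and the lactone tolerate.

Step 17
Reactants: 26 (1R,6S,7R,8R)-1-acetyl-1,8-dihydroxy nine-membered enone lactone; 27 tiglic acid
Product: 28 8-O-tiglate of 26 (C3 ketone, C10 acetyl, C1 hydroxyl free)
Conditions: 27, 2,4,6-Cl3C6H2COCl, Et3N, THF, rt; then 26, DMAP, toluene, rt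
Reagents that add atoms: tiglic acid (27), C/C=C(\C)C(=O)O
Why: Yamaguchi esterification, which should acylate only the secondary C8 hydroxyl of the open keto form because the tertiary and hemiketal hydroxyls are too hindered, and which does not isomerise the tiglate.

Step 18
Reactants: 28 8-O-tiglate (C3 ketone)
Product: 29 (1R,6S,7R,8R)-1-acetylcyclononenol C3 dimethyl ketal (key-step precursor)
Conditions: HC(OMe)3, MeOH, PPTS (cat.), 0 °C to rt
Reagents that add atoms: trimethyl orthoformate, COC(OC)OC
Why: Acid-catalysed ketalisation with an orthoester, expected to take place at C3 only because oxocarbenium formation at C10 is retarded by the adjacent hydroxyl-bearing quaternary carbon (the same effect that makes the C10 ketal of 25 slow to hydrolyse), while the ring-twisted C3 enone behaves like an ordinary ketone.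

Step 19
Reactants: 29 (1R,6S,7R,8R)-1-acetylcyclononenol C3 dimethyl ketal
Product: 32 15-O-(4-methoxybenzyl) ether of the target, via ring-expanded ketol 30 (not isolated), via methoxy ketal 31 (not isolated)
Conditions: Sc(OTf)3 (20 mol%), 4 Å MS, CH2Cl2, rt to 40 °C
Reagents that add atoms: none
Why: Proposed new method: Sc(OTf)3 should bind the C1 hydroxyl and the C10 carbonyl in a five-membered chelate that holds O–C1–C10=O syn-periplanar and places the C1–C9 bond over the carbonyl π*, so that C9 shifts suprafacially to C10 while C1 becomes the ketone (ketol 30); the closest known reaction type is the Lewis-acid α-ketol (acyloin) rearrangement used for one-carbon ring expansion in steroid D-homoannulation, not yet shown for a nine- to ten-membered ring or with a ketal trap. The ten-membered carbocycle is closed by this ring-expanding 1,2-shift, and the furanone by 5-exo-trig attack of the new C10 hydroxyl on the C3 oxocarbenium ion released from the dimethyl ketal (31), followed by loss of the second methanol across C2–C3 to give the vinylogous ester. The new stereocentre C10 is controlled by C1: in the chelate C9 lies on one face of the acetyl group only, and migration to that face gives 10R. The step needs C9 rather than C2 to migrate, which the substrate secures because both shifts are reversible and only the C9-shifted ketol has its hydroxyl 1,4 to C3 (the C2-shifted isomer could close only an oxetane), so the irreversible furanone formation drains the equilibrium. It also needs the ketal and the C1 carbinol to survive until the shift has taken place, which the acetyl group helps by disfavouring ionisation at C1, and the sieves take up the methanol.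

Step 20
Reactants: 32 15-O-(4-methoxybenzyl) ether of the target
Product: 33 target (CNP0269689.6)
Conditions: DDQ, CH2Cl2/pH 7 buffer, 0 °C
Reagents that add atoms: none
Why: Oxidative cleavage of the PMB ether by DDQ (benzylic hydride abstraction, hydrolysis of the oxocarbenium ion), which the electron-poor furanone, lactone and tiglate should tolerate.

**Compound list**

1 | (R)-5-(hydroxymethyl)dihydrofuran-2(3H)-one | O=C1CC[C@H](CO)O1 | starting material
2 | (R)-5-[(tert-butyldiphenylsilyloxy)methyl]dihydrofuran-2(3H)-one | O=C1CC[C@H](CO[Si](c2ccccc2)(c2ccccc2)C(C)(C)C)O1 | intermediate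
3 | allyl bromide | C=CCBr | starting material
4 | lithium enolate of 2 | [Li+].[O-]C1=CC[C@H](CO[Si](c2ccccc2)(c2ccccc2)C(C)(C)C)O1 | intermediate (not isolated)
5 | (3S,5R)-3-allyl-5-[(tert-butyldiphenylsilyloxy)methyl]dihydrofuran-2(3H)-one (3,5-trans) | O=C1[C@@H](CC=C)C[C@H](CO[Si](c2ccccc2)(c2ccccc2)C(C)(C)C)O1 | intermediate
6 | potassium enolate of 5 | [K+].[O-]C1=C(CC=C)C[C@H](CO[Si](c2ccccc2)(c2ccccc2)C(C)(C)C)O1 | intermediate (not isolated)
7 | (3S,5R)-3-allyl-3-hydroxy-5-[(tert-butyldiphenylsilyloxy)methyl]dihydrofuran-2(3H)-one (OH trans to the silyloxymethyl group) | O=C1[C@](O)(CC=C)C[C@H](CO[Si](c2ccccc2)(c2ccccc2)C(C)(C)C)O1 | intermediate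
8 | (3S,5R)-3-allyl-3,5-dihydroxy-6-(tert-butyldiphenylsilyloxy)hexan-2-one (in equilibrium with its lactol) | CC(=O)[C@](O)(CC=C)C[C@@H](O)CO[Si](c1ccccc1)(c1ccccc1)C(C)(C)C | intermediate (not isolated)
9 | (3S,5R)-3-allyl-2-methoxy-2-methyl-5-[(tert-butyldiphenylsilyloxy)methyl]tetrahydrofuran-3-ol (mixture at ketal carbon C2) | COC1(C)O[C@@H](CO[Si](c2ccccc2)(c2ccccc2)C(C)(C)C)C[C@@]1(O)CC=C | intermediate
10 | (3S,5R)-3-allyl-5-(hydroxymethyl)-2-methoxy-2-methyltetrahydrofuran-3-ol | COC1(C)O[C@@H](CO)C[C@@]1(O)CC=C | intermediate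
11 | (2R,4S)-4-allyl-4-hydroxy-5-methoxy-5-methyltetrahydrofuran-2-carbaldehyde | COC1(C)O[C@@H](C=O)C[C@@]1(O)CC=C | intermediate
12 | methyl acrylate | C=CC(=O)OC | starting material
13 | methyl 2-{hydroxy[(2R,4S)-4-allyl-4-hydroxy-5-methoxy-5-methyltetrahydrofuran-2-yl]methyl}acrylate (mixture at the carbinol) | COC1(C)O[C@@H](C(O)C(=C)C(=O)OC)C[C@@]1(O)CC=C | intermediate
14 | methyl (Z)-2-(bromomethyl)-3-[(2R,4S)-4-allyl-4-hydroxy-5-methoxy-5-methyltetrahydrofuran-2-yl]acrylate | COC1(C)O[C@@H](/C=C(\CBr)C(=O)OC)C[C@@]1(O)CC=C | intermediate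
15 | but-2-yne-1,4-diol | OCC#CCO | starting material
16 | 4-[(4-methoxybenzyl)oxy]but-2-yn-1-ol | OCC#CCOCc1ccc(OC)cc1 | intermediate
17 | sodium cyclic vinylalanate from 16 (five-membered Al–O–C–C=C ring) | [Na+].COCCO[Al-]1(OCCOC)OCC=C1COCc2ccc(OC)cc2 | intermediate (not isolated)
18 | (Z)-3-iodo-4-[(4-methoxybenzyl)oxy]but-2-en-1-ol | OC/C=C(\I)COCc1ccc(OC)cc1 | intermediate
19 | (Z)-3-iodo-4-[(4-methoxybenzyl)oxy]but-2-enal | O=C/C=C(\I)COCc1ccc(OC)cc1 | intermediate
20 | syn hydroxy ester (C6–OH, C12 methyl ester; open form of 21) | COC1(C)O[C@@H]([C@H]([C@@H](O)/C=C(\I)COCc2ccc(OC)cc2)C(=C)C(=O)OC)C[C@@]1(O)CC=C | intermediate (not isolated)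
21 | cis-α-methylene-γ-butyrolactone with the tetrahydrofuran ketal at C7 and the (Z)-2-iodo-3-(4-methoxybenzyloxy)prop-1-enyl group at C6 | COC1(C)O[C@@H]([C@@H]2[C@H](/C=C(\I)COCc3ccc(OC)cc3)OC(=O)C2=C)C[C@@]1(O)CC=C | intermediate
22 | secondary ozonide (1,2,4-trioxolane) of the allyl group of 21 | COC1(C)O[C@@H]([C@@H]2[C@H](/C=C(\I)COCc3ccc(OC)cc3)OC(=O)C2=C)C[C@@]1(O)CC4OCOO4 | intermediate (not isolated)
23 | aldehyde (as 21, allyl group cut down to CH2CHO) | COC1(C)O[C@@H]([C@@H]2[C@H](/C=C(\I)COCc3ccc(OC)cc3)OC(=O)C2=C)C[C@@]1(O)CC=O | intermediate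
24 | bridged nine-membered carbinol (C3–OH mixture, tetrahydrofuran ketal across C8/C1, cis-lactone at C6/C7, 4Z) | COC1(C)O[C@@H]2C[C@@]1(O)CC(O)/C(COCc4ccc(OC)cc4)=C\[C@@H]3OC(=O)C(=C)[C@H]23 | intermediate
25 | bridged nine-membered enone (C3 ketone of 24) | COC1(C)O[C@@H]2C[C@@]1(O)CC(=O)/C(COCc4ccc(OC)cc4)=C\[C@@H]3OC(=O)C(=C)[C@H]23 | intermediate
26 | (1R,6S,7R,8R)-1-acetyl-1,8-dihydroxy nine-membered enone lactone (C3 ketone) | CC(=O)[C@]1(O)CC(=O)/C(COCc3ccc(OC)cc3)=C\[C@@H]2OC(=O)C(=C)[C@@H]2[C@H](O)C1 | intermediate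
27 | tiglic acid | C/C=C(\C)C(=O)O | starting material
28 | 8-O-tiglate of 26 | CC(=O)[C@]1(O)CC(=O)/C(COCc3ccc(OC)cc3)=C\[C@@H]2OC(=O)C(=C)[C@@H]2[C@H](OC(=O)/C(C)=C/C)C1 | intermediate
29 | (1R,6S,7R,8R)-1-acetylcyclononenol C3 dimethyl ketal (key-step precursor) | CC(=O)[C@]1(O)CC(OC)(OC)/C(COCc3ccc(OC)cc3)=C\[C@@H]2OC(=O)C(=C)[C@@H]2[C@H](OC(=O)/C(C)=C/C)C1 | intermediate
30 | ring-expanded ten-membered α-ketol (C1 ketone, 10R carbinol, C3 ketal intact) | C[C@]1(O)C(=O)CC(OC)(OC)/C(COCc3ccc(OC)cc3)=C\[C@@H]2OC(=O)C(=C)[C@@H]2[C@H](OC(=O)/C(C)=C/C)C1 | intermediate (not isolated)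
31 | 3-methoxy-3,10-epoxy ketal (saturated furanone precursor, mixture at C3) | C=C1C(=O)O[C@H]2/C=C(/COCc4ccc(OC)cc4)C3(OC)CC(=O)[C@@](C)(C[C@@H](OC(=O)/C(C)=C/C)[C@@H]12)O3 | intermediate (not isolated)
32 | 15-O-(4-methoxybenzyl) ether of the target | C=C1C(=O)O[C@H]2/C=C(/COCc4ccc(OC)cc4)C3=CC(=O)[C@@](C)(C[C@@H](OC(=O)/C(C)=C/C)[C@@H]12)O3 | intermediate
33 | CNP0269689.6 | C=C1C(=O)O[C@H]2/C=C(/CO)C3=CC(=O)[C@@](C)(C[C@@H](OC(=O)/C(C)=C/C)[C@@H]12)O3 | target

**Step count**

Total: 20 steps. Longest linear sequence: 17 steps (steps 1–8 and 12–20).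

**Steps most likely to fail**

1. Step 19 (the step marked as a proposed new method). The shift may not be drained by the trap: the ketal may ionise first and eliminate or fragment at C1–C2, C2 may migrate unproductively, or a non-chelated conformer may give the 10-epimer. Fallback with known reaction types, setting out from 28 and returning at 32: treatment of 28 with Al(O-t-Bu)3 in toluene at 80 °C (the aluminium-alkoxide α-ketol rearrangement of D-homoannulation, here pulled forward by the aluminium β-diketonate of the product) would give the ring-expanded (6S,7R,8R,10R)-10-hydroxy-1,3-dione F1. Acid-catalysed cyclodehydration of this α′-hydroxy-1,3-diketone (p-TsOH cat., benzene, 50 °C) would then give 32. This detour also leaves out step 18.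

2. Step 12. The aldehyde may attack the wrong face of C7 relative to C8 (for example if the ring oxygen chelates the metal), which would give the cis-lactone of the wrong absolute sense at C6 and C7. Fallback, setting out from 14 and returning at 20 and 21: borylation of 14 (B2pin2, Pd2(dba)3 cat., DMSO, rt) would give the allyl pinacolboronate F2. Allylboration of enal 19 with F2 under a chiral phosphoric acid (TRIP, 5 mol%, toluene, −30 °C) puts the aldehyde face under catalyst control, while the closed chair still transfers the Z geometry into the syn relationship. This gives hydroxy ester 20 and, after PPTS, lactone 21.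

3. Step 14. Closure of the bridged nine-membered ring may lose to oligomerisation or to reduction of the vinyl iodide. Fallback, setting out from 23 and returning at 25 (step 15 is then not needed): Pinnick oxidation (NaClO2, NaH2PO4, 2-methyl-2-butene, t-BuOH/H2O) would give the carboxylic acid F3. Thioesterification (EtSH, DCC, DMAP, CH2Cl2) would give the S-ethyl thioester F4. Stannylation of the vinyl iodide ((Me3Sn)2, Pd(PPh3)4 cat., toluene, 80 °C) would give the vinylstannane F5. Intramolecular thioester–stannane ketone synthesis (Pd2(dba)3, tri(2-furyl)phosphine, CuOP(O)Ph2, THF, 50 °C, high dilution) would then close the ring directly to enone 25.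

Further compounds
F1 | step 19 | (6S,7R,8R,10R)-10-hydroxy-1,3-dioxo ten-membered lactone tiglate (ring-expanded α′-hydroxy-1,3-diketone) | C[C@]1(O)C(=O)CC(=O)/C(COCc3ccc(OC)cc3)=C\[C@@H]2OC(=O)C(=C)[C@@H]2[C@H](OC(=O)/C(C)=C/C)C1
F2 | step 12 | methyl (E)-2-[(4,4,5,5-tetramethyl-1,3,2-dioxaborolan-2-yl)methyl]-3-[(2R,4S)-4-allyl-4-hydroxy-5-methoxy-5-methyltetrahydrofuran-2-yl]acrylate | COC1(C)O[C@@H](/C=C(\CB2OC(C)(C)C(C)(C)O2)C(=O)OC)C[C@@]1(O)CC=C
F3 | step 14 | carboxylic acid from aldehyde 23 (C3 carboxyl) | COC1(C)O[C@@H]([C@@H]2[C@H](/C=C(\I)COCc3ccc(OC)cc3)OC(=O)C2=C)C[C@@]1(O)CC(=O)O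
F4 | step 14 | S-ethyl thioester of F3 | COC1(C)O[C@@H]([C@@H]2[C@H](/C=C(\I)COCc3ccc(OC)cc3)OC(=O)C2=C)C[C@@]1(O)CC(=O)SCC
F5 | step 14 | vinyl trimethylstannane from F4 (SnMe3 in place of iodine at C4) | COC1(C)O[C@@H]([C@@H]2[C@H](/C=C(\[Sn](C)(C)C)COCc3ccc(OC)cc3)OC(=O)C2=C)C[C@@]1(O)CC(=O)SCC
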